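**Plan**

- Retrosynthesis: after removal of six benzyl ethers, one operation cuts the C4–C8 interflavan bond and moves C2 of the upper ring C back from C3 to C4. Ring C thereby contracts to a cis-2-aryl-2,3-dihydrobenzofuran whose formyl carbon is the former C3 (its oxygen is the later 3-OH). The temporary C2–C4 bond is then cut as a carbenoid C–H insertion, and two aryl ether bonds lead back to simple phenols.
- Forward order: rings A and B are joined by an ether; the five-membered ring O1–C2–C4–C4a–C8a is closed by C–H insertion; the ester is reduced to the aldehyde; ring C becomes six-membered by a 1,2-shift that attaches the lower unit in the same operation; hydrogenolysis ends the route.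
- Enabling feature: O7 is para to C4a (O1 ortho), so C4 can carry a quinone-methide-type positive charge. C2 bears O1 and the electron-rich ring B and migrates easily. C3 is the only carbon of ring C without an aryl group and can wait outside the ring at the aldehyde level.
- Stereochemistry: upper C2 from the chiral rhodium carboxylate (retained in the shift); upper C3 and C4 from the anti geometry of the shift on the cis aldehyde; lower C2 and C3 from (+)-afzelechin.

Key step: step 7

Remark: (+)-afzelechin is taken as a purchasable phytochemical standard; Rh2(R-PTTL)4 is assumed to give the (2S,3R) series on this substrate, and its mirror-image catalyst is used if the sense of induction is the opposite.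

**Route**

Step 1
Reactants: 1 methyl 2-(2,4-dihydroxyphenyl)acetate
Product: 2 methyl 2-[4-(benzyloxy)-2-hydroxyphenyl]acetate
Conditions: BnBr (1.0 equiv), K2CO3, acetone, 0 °C → rt
Reagents that add atoms: benzyl bromide, BrCc1ccccc1
Why: Williamson etherification, in which the unhindered 4-OH (para to the side chain) should react before the 2-OH that is flanked by the CH2CO2Me group.

Step 2
Reactants: 2 methyl 2-[4-(benzyloxy)-2-hydroxyphenyl]acetate; 3 3,4-bis(benzyloxy)benzyl chloride
Product: 4 methyl 2-{4-(benzyloxy)-2-[3,4-bis(benzyloxy)benzyloxy]phenyl}acetate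
Conditions: K2CO3, NaI (cat.), DMF, 50 °C
Reagents that add atoms: none
Why: Williamson etherification (with in situ Finkelstein exchange) of the remaining phenol by an activated benzylic chloride, which brings in ring B and the future C2.

Step 3
Reactants: 4 methyl 2-{4-(benzyloxy)-2-[3,4-bis(benzyloxy)benzyloxy]phenyl}acetate
Product: 5 methyl 2-{4-(benzyloxy)-2-[3,4-bis(benzyloxy)benzyloxy]phenyl}-2-diazoacetate
Conditions: p-ABSA, DBU, MeCN, 0 °C → rt
Reagents that add atoms: 4-acetamidobenzenesulfonyl azide (p-ABSA), CC(=O)Nc1ccc(cc1)S(=O)(=O)N=[N+]=[N-]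
Why: Regitz diazo transfer to the benzylic position of an arylacetate, the standard entry to aryldiazoacetates.

Step 4
Reactants: 5 methyl 2-{4-(benzyloxy)-2-[3,4-bis(benzyloxy)benzyloxy]phenyl}-2-diazoacetate
Product: 6 methyl (2S,3R)-6-(benzyloxy)-2-[3,4-bis(benzyloxy)phenyl]-2,3-dihydro-1-benzofuran-3-carboxylate (cis)
Conditions: Rh2(R-PTTL)4 (dirhodium tetrakis[N-phthaloyl-(R)-tert-leucinate], 1 mol %), toluene, −60 °C
Reagents that add atoms: none
Why: Intramolecular 1,5 C–H insertion of the rhodium carbenoid into the ortho benzylic ether C–H (the other benzylic positions are out of reach) is a well-precedented route to cis-2-aryl-2,3-dihydrobenzofuran-3-carboxylates, with the chiral carboxylate ligands setting C2 and the kinetic cis C3.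

Step 5
Reactants: 6 methyl (2S,3R)-6-(benzyloxy)-2-[3,4-bis(benzyloxy)phenyl]-2,3-dihydro-1-benzofuran-3-carboxylate
Product: 7 (2S,3R)-6-(benzyloxy)-2-[3,4-bis(benzyloxy)phenyl]-2,3-dihydro-1-benzofuran-3-carbaldehyde (cis)
Conditions: i-Bu2AlH (1.1 equiv), CH2Cl2, −78 °C; MeOH, then aq. KNaC4H4O6 (potassium sodium tartrate); crude product used at once
Reagents that add atoms: none
Why: Low-temperature partial reduction of an ester with i-Bu2AlH stops at the aldehyde level, and the base-free work-up and direct use should preserve the cis C3 centre and avoid β-elimination of the ring oxygen.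

Step 6
Reactants: 8 (+)-afzelechin
Product: 9 5,7,4'-tri-O-benzyl-(+)-afzelechin
Conditions: BnBr (3.3 equiv), K2CO3, DMF, 0 °C → rt, N2
Reagents that add atoms: benzyl bromide, BrCc1ccccc1
Why: Williamson etherification in which only the three phenolic hydroxyls are deprotonated by K2CO3, so the secondary 3-OH stays free, as is usual for flavan-3-ols.

Step 7
Reactants: 7 (2S,3R)-6-(benzyloxy)-2-[3,4-bis(benzyloxy)phenyl]-2,3-dihydro-1-benzofuran-3-carbaldehyde; 9 5,7,4'-tri-O-benzyl-(+)-afzelechin
Product: 11 hexa-O-benzyl fisetinidol-(4α→8)-afzelechin, (2R,3S,4S)-7-(benzyloxy)-2-[3,4-bis(benzyloxy)phenyl]-4-{(2R,3S)-5,7-bis(benzyloxy)-2-[4-(benzyloxy)phenyl]-3-hydroxy-3,4-dihydro-2H-chromen-8-yl}-3,4-dihydro-2H-chromen-3-ol, via ring-expanded flavan-4-ylium trifluoroborate zwitterion 10 (not isolated)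
Conditions: BF3·OEt2 (1.5 equiv), 9 (3 equiv), CH2Cl2, −78 → −40 °C; aq. NaHCO3
Reagents that add atoms: none
Why: Proposed new method: BF3 activates the formyl group of 7 and the C2–C4 σ bond (C2 carries O1 and ring B) shifts from C4 to the formyl carbon, which expands the five-membered ring to ring C and leaves the C4 cation 10, stabilised as a quinone methide by O7 para to C4a and captured at once by C8 of 9 in a Friedel–Crafts alkylation. The closest known reaction types are the Lewis-acid semipinacol or aldehyde-to-ketone 1,2-shift onto an activated carbonyl (in reverse, a pinacol-type ring contraction of a C4-activated flavan-3-ol) and the Lewis-acid coupling of C4-electrophilic flavan-3-ols with 5,7-di-O-benzylflavan-3-ols, which runs through the same cation. Ring C is not closed by a cyclisation but arises by a suprafacial 1,2-carbon shift (five to six members), and the interflavan bond forms intermolecularly. C2 migrates with retention; C3 is set by the formyl rotamer in which the bulky BF3-bound oxygen points away from the bridged transition state (pseudo-equatorial, anti to O1), which from the cis aldehyde places O3 trans to ring B; C4 is set because the arene enters anti to the departing C2–C4 bond, that is trans to O3, so the all-trans (2R,3S,4S) unit should result. The step needs carbon migration to beat hydride migration from C4 and direct attack of 9 on the formyl carbon, and C8 to beat C6: the first is favoured by the α-oxygen and p-oxygenated aryl on C2, the relief of five-ring strain and the hindered α-branched aldehyde, the second by the 5,7-di-O-benzyl pattern of 9, which is used in excess to suppress over-alkylation.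

Step 8
Reactants: 11 hexa-O-benzyl fisetinidol-(4α→8)-afzelechin
Product: 12 fisetinidol-(4α→8)-afzelechin (CNP0322555.1)
Conditions: H2 (1 atm), Pd(OH)2/C, THF–MeOH–H2O, rt
Reagents that add atoms: none
Why: Hydrogenolysis of the six benzyl ethers under neutral conditions, which the interflavan bond of a 5-deoxy upper unit and the two C2–O1 bonds should survive.

**Compound list**

1 | methyl 2-(2,4-dihydroxyphenyl)acetate | COC(=O)Cc1ccc(O)cc1O | starting material
2 | methyl 2-[4-(benzyloxy)-2-hydroxyphenyl]acetate | COC(=O)Cc1ccc(OCc2ccccc2)cc1O | intermediate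
3 | 3,4-bis(benzyloxy)benzyl chloride | ClCc1ccc(OCc2ccccc2)c(OCc2ccccc2)c1 | starting material
4 | methyl 2-{4-(benzyloxy)-2-[3,4-bis(benzyloxy)benzyloxy]phenyl}acetate | COC(=O)Cc1ccc(OCc2ccccc2)cc1OCc1ccc(OCc2ccccc2)c(OCc2ccccc2)c1 | intermediate
5 | methyl 2-{4-(benzyloxy)-2-[3,4-bis(benzyloxy)benzyloxy]phenyl}-2-diazoacetate | COC(=O)C(=[N+]=[N-])c1ccc(OCc2ccccc2)cc1OCc1ccc(OCc2ccccc2)c(OCc2ccccc2)c1 | intermediate
6 | methyl (2S,3R)-6-(benzyloxy)-2-[3,4-bis(benzyloxy)phenyl]-2,3-dihydro-1-benzofuran-3-carboxylate (cis) | c1ccccc1COc1ccc2c(c1)O[C@H](c1ccc(OCc3ccccc3)c(OCc3ccccc3)c1)[C@@H]2C(=O)OC | intermediate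
7 | (2S,3R)-6-(benzyloxy)-2-[3,4-bis(benzyloxy)phenyl]-2,3-dihydro-1-benzofuran-3-carbaldehyde (cis) | c1ccccc1COc1ccc2c(c1)O[C@H](c1ccc(OCc3ccccc3)c(OCc3ccccc3)c1)[C@@H]2C=O | intermediate
8 | (+)-afzelechin, (2R,3S)-2-(4-hydroxyphenyl)-3,4-dihydro-2H-chromene-3,5,7-triol | O[C@H]1Cc2c(O)cc(O)cc2O[C@@H]1c1ccc(O)cc1 | starting material
9 | 5,7,4'-tri-O-benzyl-(+)-afzelechin, (2R,3S)-5,7-bis(benzyloxy)-2-[4-(benzyloxy)phenyl]-3,4-dihydro-2H-chromen-3-ol | O[C@H]1Cc2c(OCc3ccccc3)cc(OCc3ccccc3)cc2O[C@@H]1c1ccc(OCc2ccccc2)cc1 | intermediate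
10 | ring-expanded flavan-4-ylium trifluoroborate zwitterion (C2 and C3 as in the product, C4 cationic, O3 bound to BF3) | [CH+]1c2ccc(OCc3ccccc3)cc2O[C@H](c2ccc(OCc3ccccc3)c(OCc3ccccc3)c2)[C@H]1O[B-](F)(F)F | intermediate (not isolated)
11 | hexa-O-benzyl fisetinidol-(4α→8)-afzelechin | C(c1ccccc1)Oc1ccc([C@H]2Oc3c(c(OCc4ccccc4)cc(OCc4ccccc4)c3[C@@H]3c4ccc(OCc5ccccc5)cc4O[C@H](c4ccc(OCc5ccccc5)c(OCc5ccccc5)c4)[C@H]3O)C[C@@H]2O)cc1 | intermediate
12 | fisetinidol-(4α→8)-afzelechin, (2R,3S,4S)-2-(3,4-dihydroxyphenyl)-4-[(2R,3S)-3,5,7-trihydroxy-2-(4-hydroxyphenyl)-3,4-dihydro-2H-chromen-8-yl]-3,4-dihydro-2H-chromene-3,7-diol | Oc1ccc([C@H]2Oc3c(c(O)cc(O)c3[C@@H]3c4ccc(O)cc4O[C@H](c4ccc(O)c(O)c4)[C@H]3O)C[C@@H]2O)cc1 | target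

Total step count: 8. Longest linear sequence: 7 steps (steps 1–5, 7, 8).

**Steps most likely to fail, with fallbacks**

1. Step 7 (Proposed new method). Several processes may go wrong:
   - hydride instead of carbon migration to the activated formyl group, followed by loss of a proton and aromatisation to a benzofuran;
   - direct Friedel–Crafts attack of 9 on the formyl carbon before the shift;
   - poor facial selectivity at the formyl group, giving the C3 epimer;
   - epimerisation of the aldehyde at C3 before it reacts.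

   The fallback keeps a five-to-six ring expansion but uses known chemistry at the α-ketol level; it sets out from 6 and comes back at 11. Ester 6 is deprotonated with KN(SiMe3)2 in THF at −78 °C and the enolate is hydroxylated with 2-(phenylsulfonyl)-3-phenyloxaziridine to give methyl (2R,3S)-6-(benzyloxy)-2-[3,4-bis(benzyloxy)phenyl]-3-hydroxy-2,3-dihydro-1-benzofuran-3-carboxylate F1 (the C3 centre is lost later). Reduction with i-Bu2AlH at −78 °C gives the tertiary α-hydroxy aldehyde (2R,3S)-6-(benzyloxy)-2-[3,4-bis(benzyloxy)phenyl]-3-hydroxy-2,3-dihydro-1-benzofuran-3-carbaldehyde F2. An α-ketol (acyloin) rearrangement (BF3·OEt2, CH2Cl2, 0 °C), in which C2 migrates with retention to the formyl carbon while C4 becomes an aryl ketone, should give under thermodynamic control the 2,3-trans dihydroflavonol 7,3',4'-tri-O-benzyl-(2R,3R)-fustin F3. NaBH4 in EtOH–THF reduces the ketone to the 2,3-trans-3,4-trans diol (2R,3S,4R)-7-(benzyloxy)-2-[3,4-bis(benzyloxy)phenyl]-3,4-dihydro-2H-chromene-3,4-diol F4. Ionisation of F4 at C4 with TMSOTf (cat.) in CH2Cl2 at −78 °C in the presence of 9 (3 equiv), the established coupling of a flavan-3,4-diol with a 5,7-di-O-benzylflavan-3-ol, gives 11.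

2. Step 5. Over-reduction to the alcohol, epimerisation of the cis aldehyde to the trans isomer, or base-induced opening of the ring by β-elimination during isolation would all deprive step 7 of its matched substrate. The fallback sets out from 6 and comes back at 7. Ester 6 is reduced fully with LiBH4 in THF to the stable, purifiable cis alcohol [(2S,3S)-6-(benzyloxy)-2-[3,4-bis(benzyloxy)phenyl]-2,3-dihydro-1-benzofuran-3-yl]methanol F5, which has no carbonyl next to C3. F5 is oxidised immediately before step 7 with 1,1,1-triacetoxy-1,1-dihydro-1,2-benziodoxol-3(1H)-one (DMP) and NaHCO3 in CH2Cl2 at 0 °C to give 7, used without chromatography.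

3. Step 1. Alkylation may be unselective between O2 and O4, or run on to the bis-ether. The fallback sets out from 1 and comes back at 4, bypassing 2. Ester 1 is lactonised (TsOH cat., toluene, reflux, removal of MeOH) to 6-hydroxy-1-benzofuran-2(3H)-one F6, which masks O2 inside the ring. The free phenol is benzylated under Mitsunobu conditions (BnOH, PPh3, DIAD, THF) to 6-(benzyloxy)-1-benzofuran-2(3H)-one F7. One-pot methanolysis and alkylation (K2CO3, MeOH, rt; then 3, NaI, DMF, 50 °C) opens the lactone to the phenoxide methyl ester and etherifies it to give 4.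

**Further compounds**

F1 | step 7 | methyl (2R,3S)-6-(benzyloxy)-2-[3,4-bis(benzyloxy)phenyl]-3-hydroxy-2,3-dihydro-1-benzofuran-3-carboxylate | c1ccccc1COc1ccc2c(c1)O[C@H](c1ccc(OCc3ccccc3)c(OCc3ccccc3)c1)[C@]2(O)C(=O)OC
F2 | step 7 | (2R,3S)-6-(benzyloxy)-2-[3,4-bis(benzyloxy)phenyl]-3-hydroxy-2,3-dihydro-1-benzofuran-3-carbaldehyde | c1ccccc1COc1ccc2c(c1)O[C@H](c1ccc(OCc3ccccc3)c(OCc3ccccc3)c1)[C@]2(O)C=O
F3 | step 7 | 7,3',4'-tri-O-benzyl-(2R,3R)-fustin, (2R,3R)-7-(benzyloxy)-2-[3,4-bis(benzyloxy)phenyl]-3-hydroxy-2,3-dihydro-4H-chromen-4-one | O=C1c2ccc(OCc3ccccc3)cc2O[C@H](c2ccc(OCc3ccccc3)c(OCc3ccccc3)c2)[C@H]1O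
F4 | step 7 | (2R,3S,4R)-7-(benzyloxy)-2-[3,4-bis(benzyloxy)phenyl]-3,4-dihydro-2H-chromene-3,4-diol | O[C@@H]1c2ccc(OCc3ccccc3)cc2O[C@H](c2ccc(OCc3ccccc3)c(OCc3ccccc3)c2)[C@H]1O
F5 | step 5 | [(2S,3S)-6-(benzyloxy)-2-[3,4-bis(benzyloxy)phenyl]-2,3-dihydro-1-benzofuran-3-yl]methanol (cis) | c1ccccc1COc1ccc2c(c1)O[C@H](c1ccc(OCc3ccccc3)c(OCc3ccccc3)c1)[C@@H]2CO
F6 | step 1 | 6-hydroxy-1-benzofuran-2(3H)-one | O=C1Cc2ccc(O)cc2O1
F7 | step 1 | 6-(benzyloxy)-1-benzofuran-2(3H)-one | O=C1Cc2ccc(OCc3ccccc3)cc2O1
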